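**Retrosynthetic overview**
1. Feature: ring B (C1'–C6') is a free catechol beside the two aryl methyl ethers of ring A. Its carbons C2'–C3'(OH)–C4'(OH)–C5' map onto a constitutionally symmetrical 2,3-dioxygenated buta-1,3-diene. C1' and C6' map onto the two sp carbons of a propargyl group whose CH2 is C7' on lactone carbon C4.
2. Last disconnection: ring B is grown on that alkyne by a cobalt-catalysed [4+2] addition (bonds C1'–C2' and C5'–C6'), then dehydrogenated and freed of silicon. The catechol therefore never carries a protecting group that would have to be told apart from OMe.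
3. Second disconnection: the C3–C7 bond, made by trans-selective alkylation of the enolate of (R)-4-propargylbutyrolactone with 3,4-dimethoxybenzyl bromide (sets C3).
4. Third disconnection: the lactone comes from pent-4-ynoic acid by Evans alkylation with tert-butyl bromoacetate on (S)-4-benzyloxazolidinone (sets C4), borohydride reduction and acid lactonisation.
5. Ring order: ring A is bought, the lactone ring closes in step 4, ring B closes in step 7 and becomes aromatic in step 8.

Key step: step 7

Assumption: the stereodescriptors of the SMILES string are read as the (3R,4R)-trans lactone (ring A and C7 on C3, ring B and C7' on C4), and all descriptors below follow from that reading.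

**Step 1**
Reactants: 1 pent-4-ynoic acid; 2 (S)-4-benzyl-1,3-oxazolidin-2-one
Product: 4 (S)-4-benzyl-3-(pent-4-ynoyl)-1,3-oxazolidin-2-one, via mixed pivalic anhydride 3 (not isolated)
Conditions: PivCl, Et3N, THF, −20 °C; then LiCl, 2, −20 °C to rt
Reagents that add atoms: pivaloyl chloride, CC(C)(C)C(=O)Cl (its acyl group is held only by 3 and leaves again)
Why: Mixed-anhydride N-acylation of an oxazolidinone: Et3N and LiCl make the carbamate nitrogen nucleophilic enough to attack the unhindered carbonyl of 3, so no organolithium base meets the alkyne C–H and the auxiliary stereocentre is untouched.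

**Step 2**
Reactants: 4 (S)-4-benzyl-3-(pent-4-ynoyl)-1,3-oxazolidin-2-one; 5 tert-butyl bromoacetate
Product: 7 tert-butyl (3R)-3-{[(4S)-4-benzyl-2-oxo-1,3-oxazolidin-3-yl]carbonyl}hex-5-ynoate, via sodium Z-enolate 6 (not isolated)
Conditions: NaN(SiMe3)2 (1.05 equiv), THF, −78 °C; then 5, −78 to −40 °C
Reagents that add atoms: NaN(SiMe3)2, [Na+].C[Si](C)(C)[N-][Si](C)(C)C (sodium is held only by 6)
Why: Evans asymmetric alkylation: the amide base removes the imide alpha-proton, which is far more acidic than the alkyne C–H, to give the chelated Z-enolate 6, whose face on the side of the auxiliary benzyl group is blocked, so the bromoacetate adds from the opposite face and sets the (R) centre that becomes C4 of the lactone.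

**Step 3**
Reactants: 7 tert-butyl (3R)-3-{[(4S)-4-benzyl-2-oxo-1,3-oxazolidin-3-yl]carbonyl}hex-5-ynoate
Product: 8 tert-butyl (3R)-3-(hydroxymethyl)hex-5-ynoate
Conditions: LiBH4, MeOH (1 equiv each), THF, 0 °C; then H2O
Reagents that add atoms: none
Why: Reductive removal of the auxiliary with a lithium borohydride reagent: the activated exocyclic imide carbonyl is reduced at 0 °C much faster than the hindered tert-butyl ester, hydride leaves the isolated alkyne alone (which is why borane is avoided), and the stereocentre is not epimerised.

**Step 4**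
Reactants: 8 tert-butyl (3R)-3-(hydroxymethyl)hex-5-ynoate
Product: 10 (4R)-4-(prop-2-yn-1-yl)dihydrofuran-2(3H)-one, via hydroxy acid 9 (not isolated)
Conditions: TFA, CH2Cl2, rt
Reagents that add atoms: none
Why: Acidolysis of the tert-butyl ester with loss of isobutene, then spontaneous 5-exo-trig lactonisation of the gamma-hydroxy acid 9, closes the lactone ring, and the stereocentre lies beta to the carbonyl and cannot epimerise.

**Step 5**
Reactants: 11 veratryl alcohol (3,4-dimethoxybenzyl alcohol)
Product: 12 3,4-dimethoxybenzyl bromide
Conditions: PBr3, Et2O, 0 °C; used at once without chromatography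
Reagents that add atoms: phosphorus tribromide, BrP(Br)Br
Why: Standard conversion of a primary benzylic alcohol into the bromide by SN2 displacement on the phosphite ester; the electron-rich bromide is labile and is therefore made just before use.

**Step 6**
Reactants: 10 (4R)-4-(prop-2-yn-1-yl)dihydrofuran-2(3H)-one; 12 3,4-dimethoxybenzyl bromide
Product: 14 (3R,4R)-3-(3,4-dimethoxybenzyl)-4-(prop-2-yn-1-yl)dihydrofuran-2(3H)-one, via lithium enolate 13 (not isolated)
Conditions: LiN(SiMe3)2 (1.05 equiv), THF, −78 °C; then 12, −78 to −30 °C
Reagents that add atoms: LiN(SiMe3)2, [Li+].C[Si](C)(C)[N-][Si](C)(C)C (lithium is held only by 13)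
Why: Diastereoselective alkylation of a beta-substituted butyrolactone enolate, the standard entry to trans-dibenzylbutyrolactone lignans: the base takes the lactone alpha-proton in preference to the less acidic alkyne C–H, a lithium acetylide would be inert to the bromide at this temperature without a polar cosolvent, and 12 approaches the planar enolate 13 anti to the C4 propargyl group, which sets C3 as (R), trans.

**Step 7**
Reactants: 14 (3R,4R)-3-(3,4-dimethoxybenzyl)-4-(prop-2-yn-1-yl)dihydrofuran-2(3H)-one; 15 2,3-bis(trimethylsilyloxy)buta-1,3-diene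
Product: 16 (3R,4R)-4-{[4,5-bis(trimethylsilyloxy)cyclohexa-1,4-dien-1-yl]methyl}-3-(3,4-dimethoxybenzyl)dihydrofuran-2(3H)-one
Conditions: CoBr2(dppe) (10 mol%), Zn powder (20 mol%), dry ZnI2 (20 mol%), 15 (2 equiv, redistilled), CH2Cl2, rt, Ar, slow addition of 14; filtration through Et3N-deactivated silica, excess 15 removed in vacuo
Reagents that add atoms: none
Why: Proposed new method: zinc reduces CoBr2(dppe) to a monovalent cobalt species that ZnI2 renders cationic, this binds diene 15 in its s-cis form together with the terminal alkyne of 14, oxidative cyclisation makes the first C–C bond and gives an allyl/vinyl cobaltacycle, and reductive elimination makes the second (bonds C1'–C2' and C5'–C6'). The closest known reaction type is the cobalt-catalysed neutral Diels–Alder reaction of unactivated terminal alkynes with 2,3-dimethylbutadiene and with 2-(trimethylsilyloxy)butadiene, and the only new element is a diene that carries silyloxy groups on both inner carbons. Ring B closes as a six-membered carbocycle in an intermolecular [4+2] mode, the ring-closing event being C–C reductive elimination from a seven-membered cobaltacycle, and it is released as the skipped 1,4-diene. No stereocentre is created, and C3 and C4 sit outside the reacting atoms in a medium free of base, so both are carried through unchanged. Regiochemistry needs no control because 15 is constitutionally symmetrical and either orientation puts the two oxygens at C3' and C4' relative to C7'. What the step does need is chemoselectivity, for cross-addition over alkyne cyclotrimerisation and for the alkyne over lactone, silyl enol ether and veratryl ring, which excess diene, slow addition of 14, rigorously dry ZnI2 and the lack of any second pi-system in 14 able to bind cobalt should secure.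

**Step 8**
Reactants: 16 (3R,4R)-4-{[4,5-bis(trimethylsilyloxy)cyclohexa-1,4-dien-1-yl]methyl}-3-(3,4-dimethoxybenzyl)dihydrofuran-2(3H)-one
Product: 18 (3R,4R)-4-(3,4-dihydroxybenzyl)-3-(3,4-dimethoxybenzyl)dihydrofuran-2(3H)-one, via bis(trimethylsilyl) catechol ether 17 (not isolated)
Conditions: DDQ (1.0 equiv), CH2Cl2, 0 °C; filter; then 1 M HCl, THF, rt, Ar
Reagents that add atoms: none
Why: Oxidative aromatisation of a cyclohexa-1,4-diene with DDQ (hydride abstraction from a doubly allylic CH2, then proton loss) is driven by the gain of aromaticity and should be much faster than attack on the benzylic CH2 of ring A, the alternative channel through loss of silicon to the 1,2-dione converges on the same catechol by tautomerisation, and aryl trimethylsilyl ethers hydrolyse in dilute acid that leaves lactone, methyl ethers and both stereocentres alone.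

**Compound list**
1 | pent-4-ynoic acid | C#CCCC(=O)O | starting material
2 | (S)-4-benzyl-1,3-oxazolidin-2-one | O=C1N[C@@H](Cc2ccccc2)CO1 | starting material
3 | pent-4-ynoic pivalic anhydride | C#CCCC(=O)OC(=O)C(C)(C)C | intermediate
4 | (S)-4-benzyl-3-(pent-4-ynoyl)-1,3-oxazolidin-2-one | C#CCCC(=O)N1[C@@H](Cc2ccccc2)COC1=O | intermediate
5 | tert-butyl bromoacetate | CC(C)(C)OC(=O)CBr | starting material
6 | sodium (Z)-enolate of 4 | [Na+].[O-]/C(=C\CC#C)N1[C@@H](Cc2ccccc2)COC1=O | intermediate
7 | tert-butyl (3R)-3-{[(4S)-4-benzyl-2-oxo-1,3-oxazolidin-3-yl]carbonyl}hex-5-ynoate | C#CC[C@H](CC(=O)OC(C)(C)C)C(=O)N1[C@@H](Cc2ccccc2)COC1=O | intermediate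
8 | tert-butyl (3R)-3-(hydroxymethyl)hex-5-ynoate | C#CC[C@H](CC(=O)OC(C)(C)C)CO | intermediate
9 | (3R)-3-(hydroxymethyl)hex-5-ynoic acid | C#CC[C@H](CC(=O)O)CO | intermediate
10 | (4R)-4-(prop-2-yn-1-yl)dihydrofuran-2(3H)-one | C#CC[C@@H]1CC(=O)OC1 | intermediate
11 | veratryl alcohol | COc1ccc(CO)cc1OC | starting material
12 | 3,4-dimethoxybenzyl bromide | COc1ccc(CBr)cc1OC | intermediate
13 | lithium enolate of 10 | [Li+].[O-]C1=C[C@@H](CC#C)CO1 | intermediate
14 | (3R,4R)-3-(3,4-dimethoxybenzyl)-4-(prop-2-yn-1-yl)dihydrofuran-2(3H)-one | COc1ccc(C[C@H]2C(=O)OC[C@@H]2CC#C)cc1OC | intermediate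
15 | 2,3-bis(trimethylsilyloxy)buta-1,3-diene | C=C(O[Si](C)(C)C)C(=C)O[Si](C)(C)C | starting material
16 | (3R,4R)-4-{[4,5-bis(trimethylsilyloxy)cyclohexa-1,4-dien-1-yl]methyl}-3-(3,4-dimethoxybenzyl)dihydrofuran-2(3H)-one | COc1ccc(C[C@H]2C(=O)OC[C@@H]2CC2=CCC(O[Si](C)(C)C)=C(O[Si](C)(C)C)C2)cc1OC | intermediate
17 | (3R,4R)-4-[3,4-bis(trimethylsilyloxy)benzyl]-3-(3,4-dimethoxybenzyl)dihydrofuran-2(3H)-one | COc1ccc(C[C@H]2C(=O)OC[C@@H]2Cc2ccc(O[Si](C)(C)C)c(O[Si](C)(C)C)c2)cc1OC | intermediate
18 | (3R,4R)-4-(3,4-dihydroxybenzyl)-3-(3,4-dimethoxybenzyl)dihydrofuran-2(3H)-one (CNP0119683.1) | COc1ccc(C[C@H]2C(=O)OC[C@@H]2Cc2ccc(O)c(O)c2)cc1OC | target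

**Total step count:** 8. **Longest linear sequence:** 7 steps (1, 2, 3, 4, 6, 7, 8, from pent-4-ynoic acid); step 5 is a one-step side branch.

**Steps most likely to fail**

Risk 1, step 7.
- What may go wrong: the twisted, doubly oxygenated diene may bind cobalt too weakly, so that cyclotrimerisation of the alkyne overtakes the cross-addition. ZnI2 may also strip silicon from the diene before it reacts.
- Fallback (sets out from 14, comes back at 18, known chemistry only): ring B is built at the phenol level and the second oxygen is added afterwards. Alkyne 14 and commercial 2-(trimethylsilyloxy)buta-1,3-diene are combined under the same CoBr2(dppe)/Zn/ZnI2 system. This cycloaddition is established for that diene class, and the dppe ligand directs the 1,4-orientation, so the product should be the mono(silyloxy)cyclohexa-1,4-diene F1. DDQ aromatises it to the aryl silyl ether F2, and dilute HCl in THF frees the 4-alkylphenol F3. 2-Iodoxybenzoic acid in DMF at rt then oxygenates an ortho position to the ortho-quinone F4; the two ortho positions are equivalent, so only one product can arise. F4 is reduced in the same flask with aqueous Na2S2O4 to 18.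

Risk 2, step 8.
- What may go wrong: oxidation may run past the catechol level once silicon is lost. Hydride may be abstracted from the benzylic CH2 of electron-rich ring A. The enol ethers may hydrolyse early, with drift of the ring double bond into conjugation.
- Fallback (sets out from 16, comes back at 18): the oxidation is moved from the ring C–H bonds to the enediol C=C bond. One equivalent of Br2 in CH2Cl2 is added slowly to 16 at −78 °C. Electrophilic attack on the bis(silyloxy)alkene, by far the most electron-rich pi-bond present, with loss of two Me3SiBr, is the known conversion of acyloin-derived bis(silyl) enediol ethers into 1,2-diones. It should give the cyclohex-4-ene-1,2-dione F5, a non-aromatic tautomer of the target that enolises twice to 18 on warming and aqueous work-up. Oxidation and desilylation then happen in one operation, and the oxidant is used up before any catechol exists.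

Risk 3, step 6.
- What may go wrong: proton exchange among enolate, product and the alkyne C–H may cause incomplete conversion and double alkylation. The labile bromide may decay. The facial bias may be weaker because a propargyl group is slimmer than a benzyl group.
- Fallback (sets out from 10, comes back at 14): the alkyne C–H is masked first. Lactone 10 is C-silylated under mild conditions (TMSOTf, Et3N, catalytic Zn(OTf)2, CH2Cl2) to the silylalkyne lactone F6. With no acidic C–H left, LiN(iPr)2 and DMPU can be used to form the lithium enolate F7, which is alkylated with 12 anti to the now bulkier side chain to give the trans-lactone F8. Any cis isomer can be equilibrated with DBU to the more stable trans form. TBAF buffered with AcOH in THF at 0 °C then removes the silyl group and gives 14.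

**Further compounds**
F1 | step 7 | (3R,4R)-3-(3,4-dimethoxybenzyl)-4-{[4-(trimethylsilyloxy)cyclohexa-1,4-dien-1-yl]methyl}dihydrofuran-2(3H)-one | COc1ccc(C[C@H]2C(=O)OC[C@@H]2CC2=CCC(O[Si](C)(C)C)=CC2)cc1OC
F2 | step 7 | (3R,4R)-3-(3,4-dimethoxybenzyl)-4-[4-(trimethylsilyloxy)benzyl]dihydrofuran-2(3H)-one | COc1ccc(C[C@H]2C(=O)OC[C@@H]2Cc2ccc(O[Si](C)(C)C)cc2)cc1OC
F3 | step 7 | (3R,4R)-3-(3,4-dimethoxybenzyl)-4-(4-hydroxybenzyl)dihydrofuran-2(3H)-one | COc1ccc(C[C@H]2C(=O)OC[C@@H]2Cc2ccc(O)cc2)cc1OC
F4 | step 7 | (3R,4R)-3-(3,4-dimethoxybenzyl)-4-[(3,4-dioxocyclohexa-1,5-dien-1-yl)methyl]dihydrofuran-2(3H)-one | COc1ccc(C[C@H]2C(=O)OC[C@@H]2CC2=CC(=O)C(=O)C=C2)cc1OC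
F5 | step 8 | (3R,4R)-3-(3,4-dimethoxybenzyl)-4-[(4,5-dioxocyclohex-1-en-1-yl)methyl]dihydrofuran-2(3H)-one | COc1ccc(C[C@H]2C(=O)OC[C@@H]2CC2=CCC(=O)C(=O)C2)cc1OC
F6 | step 6 | (4R)-4-[3-(trimethylsilyl)prop-2-yn-1-yl]dihydrofuran-2(3H)-one | C[Si](C)(C)C#CC[C@@H]1CC(=O)OC1
F7 | step 6 | lithium enolate of F6 | [Li+].[O-]C1=C[C@@H](CC#C[Si](C)(C)C)CO1
F8 | step 6 | (3R,4R)-3-(3,4-dimethoxybenzyl)-4-[3-(trimethylsilyl)prop-2-yn-1-yl]dihydrofuran-2(3H)-one | COc1ccc(C[C@H]2C(=O)OC[C@@H]2CC#C[Si](C)(C)C)cc1OC
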